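**Plan**

Numbering used below: oxolane O1, C2 (hydroxynonadienyl arm), C3 (cyclopropyl carbinol arm), C4 (E-alkenyl arm), C5 (octadienyl arm).
Retrosynthesis: the C3-arm carbinol goes back to a ketone and the C2-arm hydroxyl to an alkoxyamine; O1–C2 and C3–C4 are then cut together into an E-enone (C2, C3 and their arms) and a trans-vinyl oxirane (O1, C5, C4); the enone is cut at its C=C (Horner–Wadsworth–Emmons) and the oxirane at its carbinol–alkenyl bond (alkenylzinc plus α-chloro aldehyde).
Forward: one cyclopropyl lactone aldehyde 6 (tandem alkylzinc addition/cyclopropanation, then lactonisation) and one skipped dienal 13 (alkyne coupling, semi-hydrogenation) each serve both halves; the oxolane then grows from the oxirane of 20 by insertion of the two enone carbons of 15, and reduction and N–O cleavage finish.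
Enabling feature: C4 carries an alkenyl group next to the O-bound C5, the mark of a vinyl oxirane opened at its allylic C–O bond by zerovalent palladium, and C3 carries a carbinol carbon that, as a ketone, makes C3/C2 the α/β carbons of a Michael acceptor; the ring is all-trans, the thermodynamic isomer.
Stereochemistry: C5 and C4 come from the oxirane (organocatalytic α-chlorination, Cornforth-controlled addition, net retention in the key step); C3 and C2 by equilibration to all-trans; the C2-arm carbinol by organocatalytic α-oxyamination; the C3-arm carbinol by CBS reduction; the lactone carbinol by amino-alcohol-catalysed zinc addition; the cyclopropane by alkoxide-directed Simmons–Smith reaction.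

Key step: step 13

Assumption: compounds 1, 2, 9, 10 and dimethyl (diazomethyl)phosphonate are bought; the face selectivity of the three amine catalysts is taken from their behaviour with simple linear aldehydes, and the mirror-image catalyst would be used should a step give the opposite centre.

**Route**

Step 1
Reactants: 1 ethyl 4-iodobutanoate; 2 (2E)-4,4-dimethoxybut-2-enal
Product: 5 ethyl (5R)-5-[(1R,2R)-2-(dimethoxymethyl)cyclopropyl]-5-hydroxypentanoate, via bis(4-ethoxy-4-oxobutyl)zinc 3 (not isolated), via allylic zinc alkoxide 4 (not isolated)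
Conditions: 1, Et2Zn, CuI (cat.), 50 °C, volatiles removed in vacuo; 2, (+)-MIB [(2R)-3-exo-morpholinoisoborneol, 4 mol %], toluene, 0 °C; then Et2Zn, CH2I2, CH2Cl2, 0 °C → rt; aq. NH4Cl
Reagents that add atoms: diiodomethane, ICI
Why: Iodine–zinc exchange gives the functionalised dialkylzinc, its amino-alcohol-catalysed 1,2-addition to the enal should set the carbinol centre R (face fixed by (+)-MIB), and the allylic zinc alkoxide then directs Simmons–Smith (Furukawa) methylene transfer to the syn face of the E-alkene (allylic hydrogen in the alkene plane), setting both cyclopropane centres in a tandem addition/cyclopropanation of established type.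

Step 2
Reactants: 5 ethyl (5R)-5-[(1R,2R)-2-(dimethoxymethyl)cyclopropyl]-5-hydroxypentanoate
Product: 6 (1R,2R)-2-[(2R)-6-oxooxan-2-yl]cyclopropane-1-carbaldehyde
Conditions: TsOH·H2O (10 mol %), acetone/H2O (10:1), rt
Reagents that add atoms: water, O
Why: Acid-catalysed acetal hydrolysis unmasks the aldehyde and the δ-hydroxy ester closes by transesterification to the six-membered lactone, with no stereocentre touched and the trans aldehyde being the stable cyclopropane epimer.

Step 3
Reactants: 6 (1R,2R)-2-[(2R)-6-oxooxan-2-yl]cyclopropane-1-carbaldehyde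
Product: 7 dimethyl (2-oxo-2-{(1R,2R)-2-[(2R)-6-oxooxan-2-yl]cyclopropyl}ethyl)phosphonate
Conditions: dimethyl (diazomethyl)phosphonate, SnCl2 (20 mol %), CH2Cl2, rt
Reagents that add atoms: dimethyl (diazomethyl)phosphonate, COP(=O)(OC)C=[N+]=[N-]
Why: Roskamp-type homologation, in which the diazo carbon adds to the SnCl2-activated aldehyde and a 1,2-hydride shift with loss of N2 gives the β-keto phosphonate directly, leaves the lactone and all stereocentres untouched.

Step 4
Reactants: 6 (1R,2R)-2-[(2R)-6-oxooxan-2-yl]cyclopropane-1-carbaldehyde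
Product: 8 (6R)-6-[(1R,2R)-2-ethynylcyclopropyl]oxan-2-one
Conditions: dimethyl (diazomethyl)phosphonate, KOtBu, THF, −78 °C → rt
Reagents that add atoms: dimethyl (diazomethyl)phosphonate, COP(=O)(OC)C=[N+]=[N-]
Why: Seyferth–Gilbert homologation, in which the diazo anion adds to the aldehyde, phosphate is lost and the alkylidene carbene rearranges by 1,2-hydride shift to the terminal alkyne, is fast at −78 °C where the lactone is not attacked.

Step 5
Reactants: 9 pent-4-yn-1-ol; 10 1-bromopent-2-yne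
Product: 11 deca-4,7-diyn-1-ol
Conditions: CuI (10 mol %), n-Bu4NCl (cat.), Cs2CO3, DMF, rt
Reagents that add atoms: none
Why: Copper acetylide substitution of the propargylic bromide builds the skipped diyne under a base too weak to isomerise it to an allene.

Step 6
Reactants: 11 deca-4,7-diyn-1-ol
Product: 12 (4Z,7Z)-deca-4,7-dien-1-ol
Conditions: H2 (1 atm), Pd/CaCO3 poisoned with Pb(OAc)2, quinoline, EtOAc, 0 °C, stopped after two equivalents of H2
Reagents that add atoms: none
Why: Syn semi-hydrogenation on lead-poisoned palladium should deliver both Z-alkenes, with quinoline holding back over-reduction.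

Step 7
Reactants: 12 (4Z,7Z)-deca-4,7-dien-1-ol
Product: 13 (4Z,7Z)-deca-4,7-dienal
Conditions: Dess–Martin periodinane, CH2Cl2, 0 °C → rt
Reagents that add atoms: none
Why: Dess–Martin oxidation of the primary alcohol is neutral enough to leave the skipped Z,Z-diene unisomerised.

Step 8
Reactants: 13 (4Z,7Z)-deca-4,7-dienal
Product: 14 (2S,4Z,7Z)-2-[(2,2,6,6-tetramethylpiperidin-1-yl)oxy]deca-4,7-dienal
Conditions: TEMPO, CuCl2 (10 mol %), (5S)-5-benzyl-2,2,3-trimethylimidazolidin-4-one·HBF4 (20 mol %), air, acetone, −10 °C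
Reagents that add atoms: TEMPO, CC1(C)CCCC(C)(C)N1[O]
Why: Organocatalytic α-oxyamination, in which the E-enamine of 13 is trapped on its open face by copper-bound TEMPO, should set C2 as S and deliver the oxygen already protected as a base-stable alkoxyamine without an N–H.

Step 9
Reactants: 7 dimethyl (2-oxo-2-{(1R,2R)-2-[(2R)-6-oxooxan-2-yl]cyclopropyl}ethyl)phosphonate; 14 (2S,4Z,7Z)-2-[(2,2,6,6-tetramethylpiperidin-1-yl)oxy]deca-4,7-dienal
Product: 15 (6R)-6-[(1R,2R)-2-{(2E,4S,6Z,9Z)-4-[(2,2,6,6-tetramethylpiperidin-1-yl)oxy]dodeca-2,6,9-trienoyl}cyclopropyl]oxan-2-one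
Conditions: LiCl, i-Pr2NEt, MeCN, 0 °C → rt
Reagents that add atoms: none
Why: Horner–Wadsworth–Emmons olefination under Masamune–Roush conditions should give the E-enone without epimerising the α-oxygenated centre or opening the lactone.

Step 10
Reactants: 13 (4Z,7Z)-deca-4,7-dienal
Product: 16 (2S,4Z,7Z)-2-chlorodeca-4,7-dienal
Conditions: N-chlorosuccinimide, (2R,5R)-2,5-diphenylpyrrolidine (10 mol %), CH2Cl2, −20 °C; succinimide precipitated with pentane, solution used at once
Reagents that add atoms: N-chlorosuccinimide, O=C1CCC(=O)N1Cl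
Why: Enamine-catalysed α-chlorination, with the C2-symmetric amine shielding one enamine face, should set the chlorine-bearing centre S, and the product is carried on crude because it racemises on silica.

Step 11
Reactants: 8 (6R)-6-[(1R,2R)-2-ethynylcyclopropyl]oxan-2-one; 16 (2S,4Z,7Z)-2-chlorodeca-4,7-dienal
Product: 19 (6R)-6-{(1R,2S)-2-[(1E,3R,4S,6Z,9Z)-4-chloro-3-hydroxydodeca-1,6,9-trien-1-yl]cyclopropyl}oxan-2-one, via alkenylzirconocene chloride 17 (not isolated), via alkenyl(methyl)zinc 18 (not isolated)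
Conditions: 8, Cp2Zr(H)Cl, CH2Cl2, rt; Me2Zn, toluene, −65 °C; 16, 0 °C; aq. NH4Cl
Reagents that add atoms: none
Why: Syn hydrozirconation of the terminal alkyne gives the E-alkenylzirconocene, transmetalation to zinc gives an alkenylzinc that spares the lactone, and its addition to the α-chloro aldehyde through a Cornforth-type transition state should give the 1,2-anti chlorohydrin (new carbinol centre R).

Step 12
Reactants: 19 (6R)-6-{(1R,2S)-2-[(1E,3R,4S,6Z,9Z)-4-chloro-3-hydroxydodeca-1,6,9-trien-1-yl]cyclopropyl}oxan-2-one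
Product: 20 (6R)-6-[(1R,2S)-2-{(E)-2-[(2R,3R)-3-[(2Z,5Z)-octa-2,5-dien-1-yl]oxiran-2-yl]ethenyl}cyclopropyl]oxan-2-one
Conditions: NaH, THF, 0 °C
Reagents that add atoms: none
Why: Williamson closure (3-exo-tet) of the alkoxide on the chlorine-bearing carbon proceeds with inversion there, so the anti-chlorohydrin gives the trans-(2R,3R)-oxirane.

Step 13
Reactants: 15 (6R)-6-[(1R,2R)-2-{(2E,4S,6Z,9Z)-4-[(2,2,6,6-tetramethylpiperidin-1-yl)oxy]dodeca-2,6,9-trienoyl}cyclopropyl]oxan-2-one; 20 (6R)-6-[(1R,2S)-2-{(E)-2-[(2R,3R)-3-[(2Z,5Z)-octa-2,5-dien-1-yl]oxiran-2-yl]ethenyl}cyclopropyl]oxan-2-one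
Product: 21 (6R)-6-[(1R,2R)-2-({(2S,3S,4S,5R)-5-[(2Z,5Z)-octa-2,5-dien-1-yl]-4-[(E)-2-{(1S,2R)-2-[(2R)-6-oxooxan-2-yl]cyclopropyl}ethenyl]-2-{(1S,3Z,6Z)-1-[(2,2,6,6-tetramethylpiperidin-1-yl)oxy]nona-3,6-dien-1-yl}oxolan-3-yl}carbonyl)cyclopropyl]oxan-2-one
Conditions: Pd2(dba)3·CHCl3 (2.5 mol %), dppe (6 mol %), THF, 0 °C → rt, 20 added over 4 h to 15 (1.3 equiv); then DBU (20 mol %), rt
Reagents that add atoms: none
Why: Proposed new method: zerovalent palladium ionises the allylic C–O bond of oxirane 20 with inversion to a zwitterionic syn,syn-η3-allylpalladium alkoxide, the alkoxide adds reversibly to the β-carbon of enone 15 (oxa-Michael) and the ketone enolate so formed attacks the near allyl terminus anti to palladium, so that the three-membered ether grows by the two enone carbons into the oxolane (formal [3+2] ring expansion, 5-exo closure at C3–C4, the seven-membered alternative through the far terminus being slower). The closest known reaction type is the Pd-catalysed [3+2] cycloaddition of butadiene monoxide and other terminal vinyl oxiranes with doubly activated olefins, nitroalkenes and aryl enones; an internal trans-2,3-dialkyl vinyl oxirane combined with an aliphatic γ-oxygenated enone has not been shown. Oxolane C5 keeps the oxirane configuration because its C–O bond is never broken, and C4 is formed with net retention (two inversions), which from the trans-oxirane gives the 4,5-trans ring and the E-alkene. C3 (α to the ketone, epimerisable by enolisation) and C2 (epimerisable by retro-oxa-Michael and re-closure) are relayed from C4 under thermodynamic control, the DBU finish being meant to drive the mixture to the all-trans oxolane in which the four substituents avoid one another. The step needs the bimolecular oxa-Michael capture to outrun β-hydride isomerisation of the opened oxirane, which slow addition of 20 to an excess of 15 with a chelating diphosphine is meant to secure, while cyclopropanes, lactones, the N–O bond and the skipped dienes are not substrates for zerovalent palladium under these conditions.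

Step 14
Reactants: 21 (oxolanyl cyclopropyl ketone, as named in step 13)
Product: 22 (6R)-6-[(1R,2R)-2-[(R)-hydroxy{(2S,3R,4S,5R)-5-[(2Z,5Z)-octa-2,5-dien-1-yl]-4-[(E)-2-{(1S,2R)-2-[(2R)-6-oxooxan-2-yl]cyclopropyl}ethenyl]-2-{(1S,3Z,6Z)-1-[(2,2,6,6-tetramethylpiperidin-1-yl)oxy]nona-3,6-dien-1-yl}oxolan-3-yl}methyl]cyclopropyl]oxan-2-one
Conditions: 2-methyl-CBS-oxazaborolidine (0.5 equiv, the enantiomer that delivers the R carbinol), catecholborane, toluene, −78 °C; MeOH, pH 7 buffer
Reagents that add atoms: none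
Why: Corey–Bakshi–Shibata reduction, in which the oxazaborolidine of the appropriate hand binds the ketone with the branched oxolanyl group as the large and cyclopropyl as the small substituent, should deliver hydride to give the (R)-carbinol, and catecholborane leaves lactones and alkenes alone at −78 °C.

Step 15
Reactants: 22 (alkoxyamine-protected diol precursor, as named in step 14)
Product: 23 (6R)-6-[(1R,2R)-2-[(R)-hydroxy{(2S,3R,4S,5R)-2-[(1S,3Z,6Z)-1-hydroxynona-3,6-dien-1-yl]-5-[(2Z,5Z)-octa-2,5-dien-1-yl]-4-[(E)-2-{(1S,2R)-2-[(2R)-6-oxooxan-2-yl]cyclopropyl}ethenyl]oxolan-3-yl}methyl]cyclopropyl]oxan-2-one (CNP0273074.2)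
Conditions: Zn dust, AcOH/THF/H2O (3:1:1), 50 °C
Reagents that add atoms: none
Why: Zinc in acetic acid cleaves the alkoxyamine N–O bond reductively and frees the last hydroxyl without touching lactones, alkenes, cyclopropanes or any stereocentre.

**Compound list**

1 | ethyl 4-iodobutanoate | CCOC(=O)CCCI | starting material
2 | (2E)-4,4-dimethoxybut-2-enal | COC(OC)/C=C/C=O | starting material
3 | bis(4-ethoxy-4-oxobutyl)zinc | CCOC(=O)CCC[Zn]CCCC(=O)OCC | intermediate (not isolated)
4 | (4-ethoxy-4-oxobutyl)zinc alkoxide of ethyl (5R,6E)-5-hydroxy-8,8-dimethoxyoct-6-enoate | CCOC(=O)CCC[C@@H](O[Zn]CCCC(=O)OCC)/C=C/C(OC)OC | intermediate (not isolated)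
5 | ethyl (5R)-5-[(1R,2R)-2-(dimethoxymethyl)cyclopropyl]-5-hydroxypentanoate | CCOC(=O)CCC[C@@H](O)[C@@H]1C[C@H]1C(OC)OC | intermediate
6 | (1R,2R)-2-[(2R)-6-oxooxan-2-yl]cyclopropane-1-carbaldehyde | O=C[C@@H]1C[C@H]1[C@H]1CCCC(=O)O1 | intermediate
7 | dimethyl (2-oxo-2-{(1R,2R)-2-[(2R)-6-oxooxan-2-yl]cyclopropyl}ethyl)phosphonate | COP(=O)(OC)CC(=O)[C@@H]1C[C@H]1[C@H]1CCCC(=O)O1 | intermediate
8 | (6R)-6-[(1R,2R)-2-ethynylcyclopropyl]oxan-2-one | C#C[C@@H]1C[C@H]1[C@H]1CCCC(=O)O1 | intermediate
9 | pent-4-yn-1-ol | C#CCCCO | starting material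
10 | 1-bromopent-2-yne | CCC#CCBr | starting material
11 | deca-4,7-diyn-1-ol | CCC#CCC#CCCCO | intermediate
12 | (4Z,7Z)-deca-4,7-dien-1-ol | CC/C=C\C/C=C\CCCO | intermediate
13 | (4Z,7Z)-deca-4,7-dienal | CC/C=C\C/C=C\CCC=O | intermediate
14 | (2S,4Z,7Z)-2-[(2,2,6,6-tetramethylpiperidin-1-yl)oxy]deca-4,7-dienal | CC/C=C\C/C=C\C[C@H](ON1C(C)(C)CCCC1(C)C)C=O | intermediate
15 | (6R)-6-[(1R,2R)-2-{(2E,4S,6Z,9Z)-4-[(2,2,6,6-tetramethylpiperidin-1-yl)oxy]dodeca-2,6,9-trienoyl}cyclopropyl]oxan-2-one | CC/C=C\C/C=C\C[C@H](ON1C(C)(C)CCCC1(C)C)/C=C/C(=O)[C@@H]1C[C@H]1[C@H]1CCCC(=O)O1 | intermediate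
16 | (2S,4Z,7Z)-2-chlorodeca-4,7-dienal | CC/C=C\C/C=C\C[C@H](Cl)C=O | intermediate
17 | E-alkenylzirconocene chloride from syn addition of Cp2Zr(H)Cl to 8, zirconium on the terminal carbon, ring centres as in 8 | Cl[Zr](/C=C/[C@@H]1C[C@H]1[C@H]1CCCC(=O)O1)(C1C=CC=C1)C1C=CC=C1 | intermediate (not isolated)
18 | E-alkenyl(methyl)zinc from 17 by transmetalation, ring centres as in 8 | C[Zn]/C=C/[C@@H]1C[C@H]1[C@H]1CCCC(=O)O1 | intermediate (not isolated)
19 | (6R)-6-{(1R,2S)-2-[(1E,3R,4S,6Z,9Z)-4-chloro-3-hydroxydodeca-1,6,9-trien-1-yl]cyclopropyl}oxan-2-one | CC/C=C\C/C=C\C[C@H](Cl)[C@H](O)/C=C/[C@@H]1C[C@H]1[C@H]1CCCC(=O)O1 | intermediate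
20 | (6R)-6-[(1R,2S)-2-{(E)-2-[(2R,3R)-3-[(2Z,5Z)-octa-2,5-dien-1-yl]oxiran-2-yl]ethenyl}cyclopropyl]oxan-2-one | CC/C=C\C/C=C\C[C@H]1O[C@@H]1/C=C/[C@@H]1C[C@H]1[C@H]1CCCC(=O)O1 | intermediate
21 | (6R)-6-[(1R,2R)-2-({(2S,3S,4S,5R)-5-[(2Z,5Z)-octa-2,5-dien-1-yl]-4-[(E)-2-{(1S,2R)-2-[(2R)-6-oxooxan-2-yl]cyclopropyl}ethenyl]-2-{(1S,3Z,6Z)-1-[(2,2,6,6-tetramethylpiperidin-1-yl)oxy]nona-3,6-dien-1-yl}oxolan-3-yl}carbonyl)cyclopropyl]oxan-2-one | CC/C=C\C/C=C\C[C@H](ON3C(C)(C)CCCC3(C)C)[C@H]1O[C@H](C/C=C\C/C=C\CC)[C@@H](/C=C/[C@@H]2C[C@H]2[C@H]2CCCC(=O)O2)[C@@H]1C(=O)[C@@H]1C[C@H]1[C@H]1CCCC(=O)O1 | intermediate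
22 | (6R)-6-[(1R,2R)-2-[(R)-hydroxy{(2S,3R,4S,5R)-5-[(2Z,5Z)-octa-2,5-dien-1-yl]-4-[(E)-2-{(1S,2R)-2-[(2R)-6-oxooxan-2-yl]cyclopropyl}ethenyl]-2-{(1S,3Z,6Z)-1-[(2,2,6,6-tetramethylpiperidin-1-yl)oxy]nona-3,6-dien-1-yl}oxolan-3-yl}methyl]cyclopropyl]oxan-2-one | CC/C=C\C/C=C\C[C@H](ON3C(C)(C)CCCC3(C)C)[C@H]1O[C@H](C/C=C\C/C=C\CC)[C@@H](/C=C/[C@@H]2C[C@H]2[C@H]2CCCC(=O)O2)[C@@H]1[C@H](O)[C@@H]1C[C@H]1[C@H]1CCCC(=O)O1 | intermediate
23 | (6R)-6-[(1R,2R)-2-[(R)-hydroxy{(2S,3R,4S,5R)-2-[(1S,3Z,6Z)-1-hydroxynona-3,6-dien-1-yl]-5-[(2Z,5Z)-octa-2,5-dien-1-yl]-4-[(E)-2-{(1S,2R)-2-[(2R)-6-oxooxan-2-yl]cyclopropyl}ethenyl]oxolan-3-yl}methyl]cyclopropyl]oxan-2-one | CC/C=C\C/C=C\C[C@H](O)[C@H]1O[C@H](C/C=C\C/C=C\CC)[C@@H](/C=C/[C@@H]2C[C@H]2[C@H]2CCCC(=O)O2)[C@@H]1[C@H](O)[C@@H]1C[C@H]1[C@H]1CCCC(=O)O1 | target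

**Step count**

Total steps: 15. Longest linear sequence: 9 (steps 5, 6, 7, 10, 11, 12, 13, 14, 15).

**Steps most likely to fail**

Step 13. The opened oxirane may isomerise by β-hydride shift to a dienol or ketone faster than the singly activated enone captures its alkoxide, or the enolate may close sluggishly on the hindered internal allyl terminus. The fallback uses known chemistry: the acceptor is raised to a doubly activated alkylidene β-keto ester, the olefin class for which this cycloaddition is established. It sets out from 6. Roskamp homologation with tert-butyl diazoacetate and SnCl2 gives tert-butyl 3-oxo-3-{(1R,2R)-2-[(2R)-6-oxooxan-2-yl]cyclopropyl}propanoate F1. Knoevenagel condensation of this with 14 (piperidinium acetate, 0 °C) gives the alkylidene β-keto ester F2 as an inconsequential E/Z mixture. Cycloaddition of this with 20 under Pd2(dba)3·CHCl3/PPh3 gives the 3-(tert-butoxycarbonyl) derivative of 21, F3, with a quaternary oxolane C3. Trifluoroacetic acid then cleaves the tert-butyl ester, the β-keto acid loses CO2 on gentle warming, and DBU equilibration of C3 comes back to the route at 21.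

Step 11. Cp2Zr(H)Cl may reduce the lactone in competition with the alkyne, or the alkenylzinc may add slowly enough for the α-chloro aldehyde to epimerise and for the anti preference to erode. The fallback changes the organometallic and its precursor. It sets out from 6: Takai olefination (CHI3, CrCl2, THF/dioxane) gives (6R)-6-{(1R,2R)-2-[(E)-2-iodoethenyl]cyclopropyl}oxan-2-one F4. Nozaki–Hiyama–Kishi coupling of this with 16 (CrCl2, NiCl2 cat., DMSO/THF, rt), through an alkenylchromium species that ignores lactones, comes back to the route at 19.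

Step 14. Facial discrimination may be poor because both ketone substituents are secondary carbons and the oxolane oxygen can bind boron. The fallback replaces reagent control by chelate control to the epimer followed by inversion. It sets out from 21: Zn(BH4)2 (Et2O, −20 °C), with zinc bridging the ketone and the ring oxygen and hydride arriving anti to oxolane C4, should give the (S)-carbinol epimer of 22, F5. Mitsunobu esterification (4-nitrobenzoic acid, PPh3, DIAD) inverts this to the (R)-4-nitrobenzoate of 22, F6. Methanolysis (K2CO3, MeOH, 0 °C, then PPTS to re-close any opened lactone) comes back to the route at 22.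

**Further compounds**

F1 | step 13 | tert-butyl 3-oxo-3-{(1R,2R)-2-[(2R)-6-oxooxan-2-yl]cyclopropyl}propanoate | CC(C)(C)OC(=O)CC(=O)[C@@H]1C[C@H]1[C@H]1CCCC(=O)O1
F2 | step 13 | tert-butyl (4S,6Z,9Z)-2-({(1R,2R)-2-[(2R)-6-oxooxan-2-yl]cyclopropyl}carbonyl)-4-[(2,2,6,6-tetramethylpiperidin-1-yl)oxy]dodeca-2,6,9-trienoate (2E/2Z mixture) | CC/C=C\C/C=C\C[C@H](ON1C(C)(C)CCCC1(C)C)C=C(C(=O)OC(C)(C)C)C(=O)[C@@H]1C[C@H]1[C@H]1CCCC(=O)O1
F3 | step 13 | 3-(tert-butoxycarbonyl) derivative of 21 (ester on the quaternary oxolane C3, either C3 configuration) | CC/C=C\C/C=C\C[C@H](ON3C(C)(C)CCCC3(C)C)[C@H]1O[C@H](C/C=C\C/C=C\CC)[C@@H](/C=C/[C@@H]2C[C@H]2[C@H]2CCCC(=O)O2)C1(C(=O)OC(C)(C)C)C(=O)[C@@H]1C[C@H]1[C@H]1CCCC(=O)O1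
F4 | step 11 | (6R)-6-{(1R,2R)-2-[(E)-2-iodoethenyl]cyclopropyl}oxan-2-one | I/C=C/[C@@H]1C[C@H]1[C@H]1CCCC(=O)O1
F5 | step 14 | (S)-carbinol epimer of 22 at the C3-arm carbinol | CC/C=C\C/C=C\C[C@H](ON3C(C)(C)CCCC3(C)C)[C@H]1O[C@H](C/C=C\C/C=C\CC)[C@@H](/C=C/[C@@H]2C[C@H]2[C@H]2CCCC(=O)O2)[C@@H]1[C@@H](O)[C@@H]1C[C@H]1[C@H]1CCCC(=O)O1
F6 | step 14 | (R)-4-nitrobenzoate of 22 at the C3-arm carbinol | CC/C=C\C/C=C\C[C@H](ON3C(C)(C)CCCC3(C)C)[C@H]1O[C@H](C/C=C\C/C=C\CC)[C@@H](/C=C/[C@@H]2C[C@H]2[C@H]2CCCC(=O)O2)[C@@H]1[C@H](OC(=O)c4ccc(cc4)[N+](=O)[O-])[C@@H]1C[C@H]1[C@H]1CCCC(=O)O1
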